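If we repeat these flasks, we should watch the charge before the clock, because the noon run reads 41.4% tris adduct at 0.833 d and 41.4% at 4.00 d, so it stands still well before the time asked.

common to all: substrate 0.10 M
- noon: coupling partner 0.18 M; run made earlier
- midnight: coupling partner 0.58 M; run made earlier
- red: coupling partner 0.150 M; time 4.0 d
- teal: coupling partner 0.300 M; time 4.0 d
- violet: coupling partner 0.400 M; time 4.0 d

| run | time / d | tris adduct / % | bis adduct / % |
|---|---|---|---|
| noon | 0.833 | 41.4 | 15.2 |
| noon | 1.67 | 40.1 | 16.0 |
| noon | 2.50 | 39.3 | 14.2 |
| noon | 3.00 | 40.9 | 14.7 |
| noon | 4.00 | 41.4 | 17.4 |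
| midnight | 0.333 | 101.2 | 1.4 |
| midnight | 0.625 | 100.4 | 1.1 |
| midnight | 1.04 | 101.4 | 0 |
| midnight | 2.00 | 99.7 | 0 |
| midnight | 4.00 | 99.9 | 0 |

(readings scatter by 1 percentage point)

- how much tris adduct is there at the end, in percent of the substrate charged: for each flask in turn (red, teal, violet)



Red has 0.500, teal 1.00 and violet 1.33 in the ratio we carry, the cover, which is [coupling partner] charged over 3 times [substrate] charged; noon has 0.600 and midnight 1.93. Cover one is the crossing. Below it coupling partner is the limiting reagent and the cover is the ceiling on tris adduct, which gives 50.0% for red, while teal stands at the crossing with a ceiling of >99.9%. Above it substrate limits, and violet should keep 25.0% of its partner.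

Our reckoning tightens these bounds from noon. We take it that a smaller charge fills its ceiling no better, which brings red down to 34.5%. We also take it that removing partner costs at most one tris adduct per partner, which puts our estimate of red above 11.4%, and that added partner yields at least one tris adduct per 3, which puts our estimate of teal at 81.4% or more and closes violet at 100%.

The forecast, holding that “about 0.025 M is lost”, gives 31%, 86% and 99.5%: the first two lie inside our brackets, the third 0.5 percentage points under the closed one.

The flasks give 28.2%, 99.1% and 100%, so teal stands 13 points above the forecast.

    coupling partner + mono adduct → bis adduct + released group (k = 0.00240 L mol⁻¹ s⁻¹)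
    substrate ⇌ dormant form (K = 0.782, k = 2.17 × 10⁻⁴ s⁻¹)
    substrate + coupling partner → mono adduct + released group (k = 0.00430 L mol⁻¹ s⁻¹)
    coupling partner + bis adduct → tris adduct + released group (k = 0.00520 L mol⁻¹ s⁻¹)

In teal, at cover 1.00, the half-lives of mono adduct and bis adduct, each by its own step alone with the other concentrations as charged, are 0.27 h and 0.12 h, both far shorter than the 4.0 d allowed, and teal ends with 99.1% tris adduct. Violet, at cover 1.33, holds 100% tris adduct with 25% of its own partner charge left.

The readings are simulated on assumed constants; scatter was added.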